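## Retrosynthetic overview

1. Feature: the 31-membered ring holds only the lactone unit C1(=O)–O and the unbranched, stereocentre-free chain of 29 methylenes C2–C30. Any CH2–CH2 bond can therefore be the last C–C bond made, and C20–C21 is chosen because it divides the ring into a C20 acid and a C10 alcohol that can both be bought.
2. 12 <= hydrogenation of the C20=C21 ene-lactone 11 <= Ramberg–Bäcklund contraction (C20–C21 formed, SO2 lost) of the 32-membered alpha-chloro sulfone lactone 9, which carries SO2 between C20 and C21.
3. 9 <= NCS/mCPBA on thia-lactone 7 <= closure of the 32-membered ring at sulfur (C20 thiolate on the C21 bromide) in the open ester 6.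
4. 6 <= Fischer esterification (C1–O bond) of 20-sulfanylicosanoic acid 4 (two steps from half ester 1) with 10-bromodecan-1-ol 5.
5. Ring order: 32-membered thia-lactone (step 4), then a transient three-membered episulfone inside it (step 6), then the 31-membered lactone by loss of SO2 (step 6).

Key step: step 6

Assumption: the chlorination in step 5 is expected to fall on both sulfur-bound methylenes (C20 and C21), and step 6 should give the E alkene with some Z. The route is drawn for the C21 chloride and the E alkene; the unseparated isomers form the same C20=C21 bond and converge at the latest at 12.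

## Route

Step 1
Reactants: 1 20-methoxy-20-oxoicosanoic acid (icosanedioic acid monomethyl ester)
Product: 2 methyl 20-hydroxyicosanoate
Conditions: BH3·SMe2 (1.3 equiv), THF, 0 °C to rt; then H2O
Reagents that add atoms: none
Why: Chemoselective borane reduction: the free acid forms an acyloxyborane that is reduced far faster than the methyl ester, so only the C20 terminus should be taken down to the primary alcohol.

Step 2
Reactants: 2 methyl 20-hydroxyicosanoate
Product: 4 20-sulfanylicosanoic acid, via isothiouronium bromide 3 (not isolated)
Conditions: thiourea (3 equiv), 48% aq HBr, AcOH, reflux; then NaOH, H2O/EtOH, reflux, N2; then HCl to pH 1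
Reagents that add atoms: thiourea, NC(N)=S; water, O; hydrogen bromide, Br (bromide ion of 3 only)
Why: Alcohol-to-thiol conversion through an S-alkylisothiouronium salt: HBr activates the primary C20 hydroxyl for SN2 attack by the sulfur of thiourea, and the alkaline hydrolysis that releases the thiolate also completes the wanted saponification of the methyl ester, so sulfur installation and ester cleavage cost one operation.

Step 3
Reactants: 4 20-sulfanylicosanoic acid; 5 10-bromodecan-1-ol
Product: 6 10-bromodecyl 20-sulfanylicosanoate
Conditions: TsOH·H2O (5 mol %), toluene, reflux, Dean–Stark trap, argon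
Reagents that add atoms: none
Why: Fischer esterification with azeotropic water removal acylates the primary alcohol rather than the thiol because the oxo ester is the thermodynamic product, and in acidic toluene the un-ionised thiol leaves the primary bromide alone, which keeps the two partners of the coming ring closure apart.

Step 4
Reactants: 6 10-bromodecyl 20-sulfanylicosanoate
Product: 7 1-oxa-12-thiacyclodotriacontan-32-one (32-membered thia-lactone; sulfur between C20 and C21 of the target numbering)
Conditions: Cs2CO3 (3 equiv), degassed dry DMF, 55 °C, 6 added by syringe pump over 24 h (final 2 mM)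
Reagents that add atoms: none
Why: Intramolecular thioether synthesis (SN2, 32-exo-tet) of a cesium thiolate under pseudo-high dilution: the one-component substrate is consumed as fast as it is fed, the soft thiolate prefers the primary bromide to the ester carbonyl, and dry Cs2CO3 brings in no hydroxide or alkoxide, which is why sulfur enters as a thiol and not by double displacement with strongly basic hydrated sulfide ion.

Step 5
Reactants: 7 1-oxa-12-thiacyclodotriacontan-32-one
Product: 9 racemic 11-chloro-1-oxa-12-thiacyclodotriacontan-32-one 12,12-dioxide (SO2 between C20 and C21; chlorine on C21), via alpha-chloro sulfide 8 (not isolated)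
Conditions: NCS (1.05 equiv), CCl4, 0 °C to rt; filter; then mCPBA (2.5 equiv), CH2Cl2, 0 °C to rt
Reagents that add atoms: N-chlorosuccinimide, O=C1CCC(=O)N1Cl; mCPBA, O=C(OO)c1cccc(Cl)c1
Why: Alpha-chlorination of a dialkyl sulfide by NCS (chlorosulfonium salt, then Pummerer-type shift of chlorine to carbon) followed by peracid oxidation is the standard entry to alpha-chloro sulfones; the moisture-sensitive 8 is oxidised at once, the ester is inert to both reagents, and the new C21 stereocentre forms racemic without consequence because step 6 makes it sp2.

Step 6
Reactants: 9 racemic 11-chloro-1-oxa-12-thiacyclodotriacontan-32-one 12,12-dioxide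
Product: 11 (E)-triacont-20-en-30-olide [(21E)-oxacyclohentriacont-21-en-2-one], via episulfone 10 (not isolated)
Conditions: KOtBu (2.5 equiv), THF (5 mM), −78 °C, slowly to 0 °C; cold aq NH4Cl quench
Reagents that add atoms: none
Why: KOtBu reversibly deprotonates C20, the methylene on the far side of the sulfonyl group from chlorine, and the carbanion displaces chloride from C21 in a 1,3-elimination that forms the C20–C21 bond as episulfone 10, which loses SO2 cheletropically to leave the C20=C21 alkene. This is the Ramberg–Bäcklund reaction of a preformed cyclic alpha-chloro sulfone, a known ring contraction to medium and large cycloalkenes that is applied here to a ring that also holds an ester. The only closure event is the 3-exo-tet formation of the thiirane dioxide ring, so the 31-membered ring is never closed end to end but is cut out of the 32-membered one by excision of sulfur, and its formation does not depend on ring size. No stereocentre is kept: C21 and both episulfone carbons end as sp2 carbons, tert-butoxide should favour the E alkene by equilibrating 10 to its trans form, and step 7 removes the geometry. The selectivity needed is proton removal next to sulfur in preference to acyl attack on, or condensation of, the lactone; since the hydrogens at C20 and at C2 are of similar acidity it rests not on a pKa gap but on the fact that only the C20 carbanion has a fast irreversible exit, whereas the C2 enolate re-protonates and finds no partner at 5 mM. Attack at the carbonyl is held back by the bulk of tert-butoxide and the low temperature, and the reaction is quenched cold as soon as 9 is consumed.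

Step 7
Reactants: 11 (E)-triacont-20-en-30-olide
Product: 12 triacontan-30-olide (oxacyclohentriacontan-2-one)
Conditions: H2 (1 atm), 10% Pd/C, EtOAc, rt
Reagents that add atoms: none
Why: Heterogeneous catalytic hydrogenation of an unhindered 1,2-disubstituted alkene saturates C20=C21 from either geometry and leaves the lactone untouched, the alkene being chromatographed beforehand to remove sulfur traces that could poison the catalyst.

## Compound list

1 | 20-methoxy-20-oxoicosanoic acid | COC(=O)CCCCCCCCCCCCCCCCCCC(=O)O | starting material
2 | methyl 20-hydroxyicosanoate | COC(=O)CCCCCCCCCCCCCCCCCCCO | intermediate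
3 | S-(19-carboxynonadecyl)isothiouronium bromide | NC(=[NH2+])SCCCCCCCCCCCCCCCCCCCC(=O)O.[Br-] | intermediate (not isolated)
4 | 20-sulfanylicosanoic acid | OC(=O)CCCCCCCCCCCCCCCCCCCS | intermediate
5 | 10-bromodecan-1-ol | OCCCCCCCCCCBr | starting material
6 | 10-bromodecyl 20-sulfanylicosanoate | SCCCCCCCCCCCCCCCCCCCC(=O)OCCCCCCCCCCBr | intermediate
7 | 1-oxa-12-thiacyclodotriacontan-32-one | O=C1CCCCCCCCCCCCCCCCCCCSCCCCCCCCCCO1 | intermediate
8 | racemic 11-chloro-1-oxa-12-thiacyclodotriacontan-32-one (alpha-chloro sulfide) | O=C1CCCCCCCCCCCCCCCCCCCSC(Cl)CCCCCCCCCO1 | intermediate (not isolated)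
9 | racemic 11-chloro-1-oxa-12-thiacyclodotriacontan-32-one 12,12-dioxide | O=C1CCCCCCCCCCCCCCCCCCCS(=O)(=O)C(Cl)CCCCCCCCCO1 | intermediate
10 | trans-20,21-epithiotriacontan-30-olide S,S-dioxide (thiirane 1,1-dioxide on C20–C21; racemic, one enantiomer drawn) | O=C1CCCCCCCCCCCCCCCCCC[C@@H]2[C@@H](CCCCCCCCCO1)S2(=O)=O | intermediate (not isolated)
11 | (E)-triacont-20-en-30-olide | O=C1CCCCCCCCCCCCCCCCCC/C=C/CCCCCCCCCO1 | intermediate
12 | triacontan-30-olide (oxacyclohentriacontan-2-one) | O=C1CCCCCCCCCCCCCCCCCCCCCCCCCCCCCO1 | target

## Step count and risks

Total step count: 7. Longest linear sequence: 7 (1 to 12); 5 enters at step 3.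

**Step 6.**
- What may go wrong: tert-butoxide may add to the lactone carbonyl and open the ring. The 1,3-elimination of chloride may also be too slow at the temperatures at which the ester is safe.
- Fallback: ring opening is accepted, and the ring is closed at the C1–O bond instead.
- It sets out from 9. KOH in aqueous tBuOH/THF at 50 °C saponifies the lactone and carries out the Ramberg–Bäcklund reaction on the open chain. After acidification this gives (Z)-30-hydroxytriacont-20-enoic acid F1 (hydroxide conditions favour Z).
- Hydrogenation (H2, Pd/C, warm EtOAc/EtOH) gives 30-hydroxytriacontanoic acid F2.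
- Yamaguchi macrolactonisation (2,4,6-trichlorobenzoyl chloride, Et3N, THF; slow addition to DMAP in refluxing toluene) comes back to the route at 12.

**Step 4.**
- What may go wrong: intermolecular S-alkylation to oligomers, and air oxidation of the thiol to disulfide, may outrun the ring closure.
- Fallback: the C–S bond is made between two molecules and the 32-membered ring is closed at the ester.
- It sets out from 4 and 5, and step 3 is skipped. K2CO3 (2.5 equiv) in DMF at 50 °C alkylates the thiolate selectively. After acidification this gives 20-[(10-hydroxydecyl)sulfanyl]icosanoic acid F3.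
- Shiina macrolactonisation (2-methyl-6-nitrobenzoic anhydride, DMAP, CH2Cl2, slow addition) comes back to the route at 7.

**Step 5.**
- What may go wrong: over-chlorination, loss of HCl from the alpha-chloro sulfide toward a vinyl sulfide, and hydrolysis before the oxidation.
- Fallback: chlorine is introduced at the sulfoxide level, where every intermediate is stable to chromatography.
- It sets out from 7. NaIO4 (1.05 equiv) in aqueous MeOH/THF at 0 °C gives racemic 1-oxa-12-thiacyclodotriacontan-32-one 12-oxide F4.
- NCS with K2CO3 in CH2Cl2 at rt gives 11-chloro-1-oxa-12-thiacyclodotriacontan-32-one 12-oxide F5.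
- mCPBA in CH2Cl2 comes back to the route at 9.

Further compounds
F1 | step 6 | (Z)-30-hydroxytriacont-20-enoic acid | OCCCCCCCCC/C=C\CCCCCCCCCCCCCCCCCCC(=O)O
F2 | step 6 | 30-hydroxytriacontanoic acid | OCCCCCCCCCCCCCCCCCCCCCCCCCCCCCC(=O)O
F3 | step 4 | 20-[(10-hydroxydecyl)sulfanyl]icosanoic acid | OCCCCCCCCCCSCCCCCCCCCCCCCCCCCCCC(=O)O
F4 | step 5 | 1-oxa-12-thiacyclodotriacontan-32-one 12-oxide (racemic at sulfur) | O=C1CCCCCCCCCCCCCCCCCCCS(=O)CCCCCCCCCCO1
F5 | step 5 | 11-chloro-1-oxa-12-thiacyclodotriacontan-32-one 12-oxide (mixture of diastereomers) | O=C1CCCCCCCCCCCCCCCCCCCS(=O)C(Cl)CCCCCCCCCO1
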